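## Retrosynthetic overview

1. Numbering: decalin C1–C10, side chain C11–C22 from C9. The chain is cut at C11–C12. A C11 phenyl sulfone on the decalin is alkylated with a (2E,6E,10E)-12-silyloxyfarnesyl bromide, made from (2E,6E)-farnesol by SeO2 oxidation of its terminal E-methyl, which supplies the CH2OH on C22.
2. C11, the 9α-H and the 8α-OH go back to an 11-nor C7=C8–C9=O enone. Rubottom oxidation of the silyl enol ether from 1,4-hydrosilylation and hydroboration of the C9 methylene both strike the α face, opposite the axial C10 methyl.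
3. Structural feature used: the six ring-B carbons C5–C10, with a methyl on C8 and oxygen on C9, are the ring of (R)-carvone (carvone C5 = decalin C5). Quaternary C4 with its two methyls is carvone's isopropenyl carbon plus one hydrogen atom.
4. Ring A then lacks only C1–C3 and the C3–C4 bond. The C10 methyl and a three-carbon aldehyde arm come from two enolate alkylations, and addition of a C4 radical to the C3 aldehyde closes ring A and creates the 3β-OH.
5. Ring order: ring B from the chiral pool, ring A in step 5. No further ring is formed.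

Key step: step 5

Remark on the chemistry: 4 is carried on as its C6-epimer mixture and 31 as its C11-epimer mixture, because both centres are erased later (steps 2 and 19). The SMILES of 4 shows the major trans isomer, and those of 30 and 31 leave C11 open.

## Route

Step 1
Reactants: 1 (R)-carvone; 2 methyl iodide
Product: 4 (5R,6S)-2,6-dimethyl-5-(prop-1-en-2-yl)cyclohex-2-en-1-one (trans-6-methylcarvone), via lithium dienolate 3 (not isolated)
Conditions: LiN(i-Pr)2 (LDA, commercial solution, 1.05 equiv), THF, −78 °C; MeI, −78 → 0 °C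
Reagents that add atoms: methyl iodide (2), CI
Why: Enolate alkylation, in which kinetic α′-deprotonation at carvone C6 gives the cross-conjugated dienolate 3 and its SN2 methylation brings in the future C10 methyl; the new C6 centre does not matter because step 2 flattens it again.

Step 2
Reactants: 4 trans-6-methylcarvone; 5 allyl bromide
Product: 7 (5S,6S)-6-allyl-2,6-dimethyl-5-(prop-1-en-2-yl)cyclohex-2-en-1-one (allyl trans and methyl cis to the isopropenyl group), via lithium enolate 6 (not isolated)
Conditions: LDA (1.1 equiv), THF, −78 → −20 °C; DMPU, allyl bromide, −78 °C → rt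
Reagents that add atoms: allyl bromide (5), C=CCBr
Why: Enolate alkylation, in which allyl bromide attacks the tetrasubstituted enolate 6 on the face anti to the neighbouring isopropenyl group, which sets the quaternary centre (decalin C10) in the sense a trans ring fusion needs (the C5 descriptor changes to S only because quaternary C6 now outranks the isopropenyl carbon).

Step 3
Reactants: 7 allyl enone
Product: 9 (5S,6S)-6-(3-hydroxypropyl)-2,6-dimethyl-5-(prop-1-en-2-yl)cyclohex-2-en-1-one, via disiamylalkylborane 8 (not isolated)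
Conditions: Sia2BH (1.1 equiv, from BH3·THF + 2-methylbut-2-ene, THF, 0 °C), −10 → 0 °C; then NaBO3·4H2O, H2O, rt
Reagents that add atoms: sodium perborate (NaBO3·4H2O), [Na+].[Na+].O[B-]1(O)OO[B-](O)(O)OO1
Why: Brown hydroboration–oxidation, in which the bulky dialkylborane adds anti-Markovnikov to the monosubstituted allyl alkene far faster than to the hindered 1,1-disubstituted isopropenyl group, the electron-poor C=C or the ketone shielded by the quaternary carbon, and perborate replaces alkaline H2O2 so that Weitz–Scheffer epoxidation of the enone is avoided.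

Step 4
Reactants: 9 primary alcohol
Product: 10 (5S,6S)-2,6-dimethyl-6-(3-oxopropyl)-5-(prop-1-en-2-yl)cyclohex-2-en-1-one
Conditions: PhI(OAc)2 (1.1 equiv), TEMPO (10 mol %), CH2Cl2, rt
Reagents that add atoms: none
Why: Oxoammonium (TEMPO) oxidation of a primary alcohol stops at the aldehyde and leaves both alkenes and the enone untouched.

Step 5
Reactants: 10 keto aldehyde
Product: 13 3β-hydroxy-11-nordrim-7-en-9-one (trans-decalin; 5α-H; 10β-CH3), via C4 tertiary radical 11 (not isolated), via C3 oxyl radical 12 (not isolated)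
Conditions: Fe(acac)3 (20 mol %), PhSiH3 (2.5 equiv, slow addition), degassed EtOH (0.02 M), 60 °C, Ar
Reagents that add atoms: none
Why: Proposed new method: Fe(acac)3 and PhSiH3 in ethanol form an iron hydride that hands a hydrogen atom to the terminal CH2 of the isopropenyl group (Markovnikov metal-hydride hydrogen-atom transfer), which turns that CH2 into the second methyl on C4 and leaves the nucleophilic tertiary radical 11 on C4. Radical 11 attacks the aldehyde carbon C3 in a 6-exo-trig closure of ring A (C4–C5–C10–C1–C2–C3) to give oxyl radical 12, and this reversible addition is pulled forward because 12 is reduced at once by divalent iron and protonated by ethanol, after which ethoxide passes from iron to silicon and the hydride is regenerated. The closest known reaction type is the Fe(acac)3/PhSiH3 reductive radical cyclisation of alkene-tethered ketones to tertiary cycloalkanols, in which equally hindered oxyl radicals next to a quaternary carbon are trapped productively; an aldehyde is the less hindered and more electrophilic acceptor, but it has not been shown in this role. C3 is the only new stereocentre and is controlled by the chair transition state, in which the C5–C4 and C10–C1 bonds are equatorial on ring B and the C3=O bond points pseudo-equatorially, away from the axial hydrogens on C1 and C5, so that the 3β (equatorial) alcohol results; C5 and C10 are fixed beforehand and allow only the trans fusion. The selectivity needed is hydrogen-atom transfer to the electron-rich 1,1-disubstituted alkene in preference to the electron-poor trisubstituted C7=C8 bond and to hydrosilylation of the aldehyde, and it is secured by the polarity match of the iron hydride, by slow addition of the silane and by the fact that from C4 the enone can be reached only through four-membered or 5-endo closures. Dilution and exclusion of oxygen hold back intermolecular Giese addition and hydration of radical 11.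

Step 6
Reactants: 13 hydroxy enone
Product: 14 3β-(tert-butyldimethylsilyloxy)-11-nordrim-7-en-9-one
Conditions: TBSOTf (1.3 equiv), 2,6-lutidine (2 equiv), CH2Cl2, 0 °C
Reagents that add atoms: tert-butyldimethylsilyl triflate, CC(C)(C)[Si](C)(C)OS(=O)(=O)C(F)(F)F
Why: Silyl ether formation needs the reactive triflate because the 3β-hydroxyl sits next to quaternary C4, and the enone, which has no α′ hydrogen, is not enolised by lutidine.

Step 7
Reactants: 14 silyloxy enone
Product: 15 3β-(tert-butyldimethylsilyloxy)-9-(triethylsilyloxy)-11-nordrim-8-ene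
Conditions: Et3SiH (2 equiv), RhCl(PPh3)3 (2 mol %), THF, 50 °C
Reagents that add atoms: triethylsilane, CC[SiH](CC)CC
Why: Rhodium-catalysed 1,4-hydrosilylation of an enone with a monohydrosilane delivers hydride to C7 and silicon to oxygen, which gives the C8=C9 silyl enol ether regiospecifically without creating a stereocentre.

Step 8
Reactants: 15 silyl enol ether
Product: 17 3β-(tert-butyldimethylsilyloxy)-8α-(triethylsilyloxy)-11-nordriman-9-one (8β-CH3), via silyloxy epoxide 16 (not isolated)
Conditions: mCPBA (1.2 equiv), CH2Cl2, −20 → 0 °C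
Reagents that add atoms: mCPBA, OOC(=O)c1cccc(Cl)c1
Why: Rubottom oxidation, in which the peracid epoxidises the electron-rich C8=C9 bond from the α face opposite the adjacent axial C10 methyl and epoxide 16 opens to the C9 oxocarbenium ion with 1,4-shift of the silyl group onto the C8 oxygen, which sets C8 (8α-O, 8β-CH3) and leaves the tertiary alcohol already protected.

Step 9
Reactants: 17 α-silyloxy ketone; 18 methyltriphenylphosphonium bromide
Product: 19 3β-(tert-butyldimethylsilyloxy)-8α-(triethylsilyloxy)drim-9(11)-ene
Conditions: Ph3PCH3Br (5 equiv), KOt-Bu (4.8 equiv), toluene, rt then 100 °C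
Reagents that add atoms: methyltriphenylphosphonium bromide (18), C[P+](c1ccccc1)(c1ccccc1)c1ccccc1.[Br-]
Why: Wittig methylenation can be forced at high temperature here because C8 and C10 are fully substituted, so the ketone can neither enolise nor epimerise, and the silyl group on O8 blocks α-ketol rearrangement.

Step 10
Reactants: 19 exocyclic alkene
Product: 21 3β-(tert-butyldimethylsilyloxy)-8α-(triethylsilyloxy)driman-11-ol (9α-H; 9β-CH2OH), via C11 alkylborane 20 (not isolated)
Conditions: BH3·THF (3 equiv), THF, 0 °C → rt; then NaBO3·4H2O, H2O, rt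
Reagents that add atoms: sodium perborate (NaBO3·4H2O), [Na+].[Na+].O[B-]1(O)OO[B-](O)(O)OO1
Why: Brown hydroboration–oxidation puts boron on terminal C11 and delivers hydrogen to C9 from the α face because the two axial methyls on C8 and C10 close the β face, which sets C9 with an equatorial 9β-CH2OH, and the mild perborate work-up limits silyl transfer from O8 to O11.

Step 11
Reactants: 21 C11 alcohol
Product: 22 3β-(tert-butyldimethylsilyloxy)-11-(phenylthio)-8α-(triethylsilyloxy)drimane
Conditions: PhSSPh (2 equiv), n-Bu3P (2 equiv), THF, rt → 50 °C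
Reagents that add atoms: diphenyl disulfide, c1ccccc1SSc1ccccc1
Why: Hata reaction (redox condensation), in which the alcohol is activated as its alkoxyphosphonium salt and displaced by thiolate in an SN2 reaction at primary C11 under neutral conditions, so that no free alkoxide arises that could take over the O8 silyl group.

Step 12
Reactants: 22 sulfide
Product: 23 3β-(tert-butyldimethylsilyloxy)-11-(phenylsulfonyl)-8α-(triethylsilyloxy)drimane
Conditions: mCPBA (2.2 equiv), CH2Cl2, 0 °C
Reagents that add atoms: mCPBA, OOC(=O)c1cccc(Cl)c1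
Why: Peracid oxidation of a sulfide to the sulfone is clean here because the molecule has no alkene at this stage and both silyl ethers are inert.

Step 13
Reactants: 24 (2E,6E)-farnesol
Product: 25 (2E,6E)-farnesyl acetate
Conditions: Ac2O, pyridine, DMAP (5 mol %), CH2Cl2, rt
Reagents that add atoms: acetic anhydride, CC(=O)OC(C)=O
Why: DMAP-catalysed acetylation masks the C1 hydroxyl and deactivates the C2=C3 alkene towards the following allylic oxidation.

Step 14
Reactants: 25 farnesyl acetate
Product: 26 (2E,6E,10E)-12-hydroxy-3,7,11-trimethyldodeca-2,6,10-trien-1-yl acetate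
Conditions: SeO2 (10 mol %), t-BuOOH (2.5 equiv), salicylic acid (10 mol %), CH2Cl2, 0 °C → rt
Reagents that add atoms: tert-butyl hydroperoxide (terminal oxygen source), CC(C)(C)OO; selenium dioxide (oxygen carrier), O=[Se]=O
Why: Riley-type allylic oxidation (ene reaction, then [2,3]-sigmatropic shift) prefers the most electron-rich terminal trisubstituted alkene and by its mechanism oxidises the methyl trans to the chain, which sets the 10E geometry of the allylic alcohol.

Step 15
Reactants: 26 hydroxy acetate
Product: 27 (2E,6E,10E)-12-(tert-butyldimethylsilyloxy)-3,7,11-trimethyldodeca-2,6,10-trien-1-yl acetate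
Conditions: TBSCl, imidazole, DMF, rt
Reagents that add atoms: tert-butyldimethylsilyl chloride, CC(C)(C)[Si](C)(C)Cl
Why: Imidazole-promoted silylation of an unhindered primary allylic alcohol installs a group that leaves with the other silyl ethers in the last step.

Step 16
Reactants: 27 silyloxy acetate
Product: 28 (2E,6E,10E)-12-(tert-butyldimethylsilyloxy)-3,7,11-trimethyldodeca-2,6,10-trien-1-ol
Conditions: K2CO3 (20 mol %), MeOH, rt
Reagents that add atoms: none
Why: Base-catalysed transesterification (Zemplén-type methanolysis) removes the acetate while the silyl ether and the alkene geometries stay untouched.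

Step 17
Reactants: 28 allylic alcohol
Product: 29 (2E,6E,10E)-1-bromo-12-(tert-butyldimethylsilyloxy)-3,7,11-trimethyldodeca-2,6,10-triene
Conditions: CBr4 (1.3 equiv), PPh3 (1.4 equiv), CH2Cl2, 0 °C; used at once
Reagents that add atoms: carbon tetrabromide, BrC(Br)(Br)Br
Why: Appel reaction, in which bromide displaces the alkoxyphosphonium group at the primary allylic carbon under neutral conditions without allylic shift or loss of E geometry.

Step 18
Reactants: 23 C11 sulfone; 29 allylic bromide
Product: 31 C11-(phenylsulfonyl) tris-silyl ether of the target (C11 epimers), via C11 lithiosulfone 30 (not isolated)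
Conditions: n-BuLi (1.1 equiv), THF–DMPU, −78 °C; then 29, −78 → −20 °C
Reagents that add atoms: bromide 29 (listed under Reactants), C/C(=C\CC/C(C)=C/CC/C(C)=C/CBr)CO[Si](C)(C)C(C)(C)C
Why: Alkylation of a sulfone-stabilised carbanion (Julia-type fragment coupling) forms C11–C12 by SN2 attack on the reactive primary allylic bromide with retention of the E alkene, and the sulfonyl carbanion is stabilised enough that the O8 silyl group does not migrate to carbon.

Step 19
Reactants: 31 coupled sulfone
Product: 32 3β,22′-bis(tert-butyldimethylsilyl) 8α-triethylsilyl tris-ether of the target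
Conditions: Na(Hg) (6 %), Na2HPO4, MeOH–THF, −20 → 0 °C
Reagents that add atoms: none
Why: Reductive desulfonylation by single-electron transfer replaces the sulfonyl group by hydrogen without moving a double bond, since the sulfone is homoallylic and not allylic, and without Julia-type elimination, since neither C9 nor C12 carries a leaving group.

Step 20
Reactants: 32 tris-silyl ether
Product: 33 target CNP0200414.2
Conditions: Bu4NF (6 equiv), THF, 60 °C
Reagents that add atoms: none
Why: Fluoride-mediated desilylation removes all three silyl groups in one operation, with heating for the hindered O3 and O8 ethers, and its non-acidic medium protects the tertiary 8-ol and the trisubstituted alkenes from ionisation and cationic cyclisation.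

## Compound list

1 | (R)-(−)-carvone | CC1=CC[C@H](CC1=O)C(C)=C | starting material
2 | methyl iodide | CI | starting material
3 | lithium cross-conjugated dienolate of carvone (not isolated) | [Li]OC1=C[C@H](C(C)=C)CC=C1C | intermediate
4 | (5R,6S)-2,6-dimethyl-5-(prop-1-en-2-yl)cyclohex-2-en-1-one (trans-6-methylcarvone) | O=C1[C@@H](C)[C@H](C(C)=C)CC=C1C | intermediate
5 | allyl bromide | C=CCBr | starting material
6 | lithium enolate of 6-methylcarvone (not isolated) | [Li]OC1=C(C)[C@H](C(C)=C)CC=C1C | intermediate
7 | (5S,6S)-6-allyl-2,6-dimethyl-5-(prop-1-en-2-yl)cyclohex-2-en-1-one | O=C1[C@@](C)(CC=C)[C@H](C(C)=C)CC=C1C | intermediate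
8 | disiamyl[3-(ring C6)propyl]borane from 7 (not isolated) | O=C1[C@@](C)(CCCB(C(C)C(C)C)C(C)C(C)C)[C@H](C(C)=C)CC=C1C | intermediate
9 | (5S,6S)-6-(3-hydroxypropyl)-2,6-dimethyl-5-(prop-1-en-2-yl)cyclohex-2-en-1-one | O=C1[C@@](C)(CCCO)[C@H](C(C)=C)CC=C1C | intermediate
10 | (5S,6S)-2,6-dimethyl-6-(3-oxopropyl)-5-(prop-1-en-2-yl)cyclohex-2-en-1-one | O=C1[C@@](C)(CCC=O)[C@H](C(C)=C)CC=C1C | intermediate
11 | C4 tertiary (2-propyl) radical from 10 (not isolated) | O=C1[C@@](C)(CCC=O)[C@H]([C](C)C)CC=C1C | intermediate
12 | C3 oxyl radical of the closed decalin (not isolated) | O=C1[C@@]2(C)CC[C@H]([O])C(C)(C)[C@@H]2CC=C1C | intermediate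
13 | 3β-hydroxy-11-nordrim-7-en-9-one | O=C1[C@@]2(C)CC[C@H](O)C(C)(C)[C@@H]2CC=C1C | intermediate
14 | 3β-(tert-butyldimethylsilyloxy)-11-nordrim-7-en-9-one | O=C1[C@@]2(C)CC[C@H](O[Si](C)(C)C(C)(C)C)C(C)(C)[C@@H]2CC=C1C | intermediate
15 | 3β-(tert-butyldimethylsilyloxy)-9-(triethylsilyloxy)-11-nordrim-8-ene | CC[Si](CC)(CC)OC=1[C@@]2(C)CC[C@H](O[Si](C)(C)C(C)(C)C)C(C)(C)[C@@H]2CCC=1C | intermediate
16 | 8α,9α-epoxide of 15 (not isolated) | CC[Si](CC)(CC)O[C@]13[C@@]2(C)CC[C@H](O[Si](C)(C)C(C)(C)C)C(C)(C)[C@@H]2CC[C@@]1(C)O3 | intermediate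
17 | 3β-(tert-butyldimethylsilyloxy)-8α-(triethylsilyloxy)-11-nordriman-9-one | O=C1[C@@]2(C)CC[C@H](O[Si](C)(C)C(C)(C)C)C(C)(C)[C@@H]2CC[C@@]1(C)O[Si](CC)(CC)CC | intermediate
18 | methyltriphenylphosphonium bromide | C[P+](c1ccccc1)(c1ccccc1)c1ccccc1.[Br-] | starting material
19 | 3β-(tert-butyldimethylsilyloxy)-8α-(triethylsilyloxy)drim-9(11)-ene | C=C1[C@@]2(C)CC[C@H](O[Si](C)(C)C(C)(C)C)C(C)(C)[C@@H]2CC[C@@]1(C)O[Si](CC)(CC)CC | intermediate
20 | C11 monoalkylborane from 19 (not isolated) | BC[C@@H]1[C@@]2(C)CC[C@H](O[Si](C)(C)C(C)(C)C)C(C)(C)[C@@H]2CC[C@@]1(C)O[Si](CC)(CC)CC | intermediate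
21 | 3β-(tert-butyldimethylsilyloxy)-8α-(triethylsilyloxy)driman-11-ol | OC[C@@H]1[C@@]2(C)CC[C@H](O[Si](C)(C)C(C)(C)C)C(C)(C)[C@@H]2CC[C@@]1(C)O[Si](CC)(CC)CC | intermediate
22 | 3β-(tert-butyldimethylsilyloxy)-11-(phenylthio)-8α-(triethylsilyloxy)drimane | c1ccccc1SC[C@@H]1[C@@]2(C)CC[C@H](O[Si](C)(C)C(C)(C)C)C(C)(C)[C@@H]2CC[C@@]1(C)O[Si](CC)(CC)CC | intermediate
23 | 3β-(tert-butyldimethylsilyloxy)-11-(phenylsulfonyl)-8α-(triethylsilyloxy)drimane | O=S(=O)(c1ccccc1)C[C@@H]1[C@@]2(C)CC[C@H](O[Si](C)(C)C(C)(C)C)C(C)(C)[C@@H]2CC[C@@]1(C)O[Si](CC)(CC)CC | intermediate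
24 | (2E,6E)-farnesol | CC(C)=CCC/C(C)=C/CC/C(C)=C/CO | starting material
25 | (2E,6E)-farnesyl acetate | CC(C)=CCC/C(C)=C/CC/C(C)=C/COC(C)=O | intermediate
26 | (2E,6E,10E)-12-hydroxyfarnesyl acetate | C/C(=C\CC/C(C)=C/CC/C(C)=C/COC(C)=O)CO | intermediate
27 | (2E,6E,10E)-12-(tert-butyldimethylsilyloxy)farnesyl acetate | C/C(=C\CC/C(C)=C/CC/C(C)=C/COC(C)=O)CO[Si](C)(C)C(C)(C)C | intermediate
28 | (2E,6E,10E)-12-(tert-butyldimethylsilyloxy)farnesol | C/C(=C\CC/C(C)=C/CC/C(C)=C/CO)CO[Si](C)(C)C(C)(C)C | intermediate
29 | (2E,6E,10E)-12-(tert-butyldimethylsilyloxy)farnesyl bromide | C/C(=C\CC/C(C)=C/CC/C(C)=C/CBr)CO[Si](C)(C)C(C)(C)C | intermediate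
30 | C11-lithiated sulfone from 23 (not isolated) | [Li]C(S(=O)(=O)c1ccccc1)[C@@H]1[C@@]2(C)CC[C@H](O[Si](C)(C)C(C)(C)C)C(C)(C)[C@@H]2CC[C@@]1(C)O[Si](CC)(CC)CC | intermediate
31 | C11-(phenylsulfonyl) tris-silyl ether of the target (C11 epimers) | C/C(=C\CC/C(C)=C/CC/C(C)=C/CC([C@@H]1[C@@]2(C)CC[C@H](O[Si](C)(C)C(C)(C)C)C(C)(C)[C@@H]2CC[C@@]1(C)O[Si](CC)(CC)CC)S(=O)(=O)c1ccccc1)CO[Si](C)(C)C(C)(C)C | intermediate
32 | tris-silyl ether of the target (3β-OTBS, 8α-OTES, terminal OTBS) | C/C(=C\CC/C(C)=C/CC/C(C)=C/CC[C@@H]1[C@@]2(C)CC[C@H](O[Si](C)(C)C(C)(C)C)C(C)(C)[C@@H]2CC[C@@]1(C)O[Si](CC)(CC)CC)CO[Si](C)(C)C(C)(C)C | intermediate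
33 | CNP0200414.2, (2E,6E,10E)-13-[(1R,2R,4aR,6S,8aS)-2,6-dihydroxy-2,5,5,8a-tetramethyldecahydronaphthalen-1-yl]-2,6,10-trimethyltrideca-2,6,10-trien-1-ol | C/C(=C\CC/C(C)=C/CC/C(C)=C/CC[C@@H]1[C@@]2(C)CC[C@H](O)C(C)(C)[C@@H]2CC[C@@]1(C)O)CO | target

## Step count and risks

Total step count: 20. Longest linear sequence: 15 steps from (R)-carvone (steps 1–12, then 18–20). The farnesyl branch is 5 steps (13–17).

**Step 5 (labelled step).**
- What may go wrong: the aldehyde may be lost to direct hydrosilylation or acetal formation before the alkene is activated. The ring-closed oxyl radical may fall back by β-scission until the C4 radical is merely reduced. The face selectivity at C3 may be low.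
- Fallback (known chemistry): the acceptor is changed from aldehyde to nitrile, and C3 is set by a separate hydride reduction.
  - Setting out from 10, iodine and aqueous ammonia in THF convert the aldehyde into (5S,6S)-6-(2-cyanoethyl)-2,6-dimethyl-5-(prop-1-en-2-yl)cyclohex-2-en-1-one F1.
  - The known Fe(acac)3/PhSiH3 hydrogen-atom-transfer cyclisation of alkene-tethered nitriles, whose iminyl radical does not readily reopen, closes the same C3–C4 bond to give 3-imino-11-nordrim-7-en-9-one F2.
  - F2 is hydrolysed on work-up to 11-nordrim-7-ene-3,9-dione F3.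
  - NaBH4 in MeOH at −20 °C reduces the saturated C3 ketone by axial attack from the α face. It does so faster than it reduces the conjugated C9 ketone, which sits beside quaternary C10. The route is rejoined at 13.
  - A C3-epimer mixture from step 5 can be corrected in the same way, by Dess–Martin oxidation to F3 and the same reduction.

**Step 9.**
- What may go wrong: addition of the ylide to a carbonyl flanked by two fully substituted carbons may be too slow, with gradual loss of silyl groups at the temperature needed.
- Fallback: C11 is installed while C8 is still sp2, and the 8α-oxygen is brought in afterwards by radical hydration in place of the Rubottom oxidation.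
  - Setting out from 14, Wittig methylenation (Ph3P=CH2, THF, reflux) of the more open enone carbonyl gives 3β-(tert-butyldimethylsilyloxy)drima-7,9(11)-diene F4.
  - 9-BBN adds only to the exocyclic C9=C11 bond, from the α face, to give the B-(drim-7-en-11-yl)-9-borabicyclononane F5.
  - Perborate oxidation gives 3β-(tert-butyldimethylsilyloxy)drim-7-en-11-ol F6.
  - PhSSPh/n-Bu3P gives 3β-(tert-butyldimethylsilyloxy)-11-(phenylthio)drim-7-ene F7.
  - H2O2 with (NH4)6Mo7O24 gives 3β-(tert-butyldimethylsilyloxy)-11-(phenylsulfonyl)drim-7-ene F8 without touching the alkene.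
  - Mukaiyama hydration (Co(acac)2, PhSiH3, O2, THF) places the hydroxyl on tertiary C8. Oxygen is expected to trap the C8 radical on the α face, away from the axial C10 methyl, to give 3β-(tert-butyldimethylsilyloxy)-11-(phenylsulfonyl)driman-8α-ol F9.
  - TESOTf/2,6-lutidine brings the route back at 23.

**Step 11.**
- What may go wrong: SN2 displacement at C11 may be sluggish, because C11 hangs on C9 between two quaternary carbons. Transfer of the silyl group from O8 to O11 may also compete in steps 10 and 11.
- Fallback: C–S bond formation by a radical chain instead of substitution.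
  - Setting out from 19, anti-Markovnikov thiol–ene addition of PhSH (AIBN, toluene, 80 °C) puts the thiyl radical on terminal C11.
  - The tertiary C9 radical takes its hydrogen from PhSH on the open α face.
  - This gives 22 directly and bypasses step 10 as well, so no compound outside the list is made (F0).

## Further compounds

F1 | step 5 | (5S,6S)-6-(2-cyanoethyl)-2,6-dimethyl-5-(prop-1-en-2-yl)cyclohex-2-en-1-one | O=C1[C@@](C)(CCC#N)[C@H](C(C)=C)CC=C1C
F2 | step 5 | 3-imino-11-nordrim-7-en-9-one | O=C1[C@@]2(C)CCC(=N)C(C)(C)[C@@H]2CC=C1C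
F3 | step 5 | 11-nordrim-7-ene-3,9-dione | O=C1[C@@]2(C)CCC(=O)C(C)(C)[C@@H]2CC=C1C
F4 | step 9 | 3β-(tert-butyldimethylsilyloxy)drima-7,9(11)-diene | C=C1[C@@]2(C)CC[C@H](O[Si](C)(C)C(C)(C)C)C(C)(C)[C@@H]2CC=C1C
F5 | step 9 | B-(drim-7-en-11-yl)-9-borabicyclononane (3β-OTBS) | C(B1C2CCCC1CCC2)[C@@H]1[C@@]2(C)CC[C@H](O[Si](C)(C)C(C)(C)C)C(C)(C)[C@@H]2CC=C1C
F6 | step 9 | 3β-(tert-butyldimethylsilyloxy)drim-7-en-11-ol | OC[C@@H]1[C@@]2(C)CC[C@H](O[Si](C)(C)C(C)(C)C)C(C)(C)[C@@H]2CC=C1C
F7 | step 9 | 3β-(tert-butyldimethylsilyloxy)-11-(phenylthio)drim-7-ene | c1ccccc1SC[C@@H]1[C@@]2(C)CC[C@H](O[Si](C)(C)C(C)(C)C)C(C)(C)[C@@H]2CC=C1C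
F8 | step 9 | 3β-(tert-butyldimethylsilyloxy)-11-(phenylsulfonyl)drim-7-ene | O=S(=O)(c1ccccc1)C[C@@H]1[C@@]2(C)CC[C@H](O[Si](C)(C)C(C)(C)C)C(C)(C)[C@@H]2CC=C1C
F9 | step 9 | 3β-(tert-butyldimethylsilyloxy)-11-(phenylsulfonyl)driman-8α-ol | O=S(=O)(c1ccccc1)C[C@@H]1[C@@]2(C)CC[C@H](O[Si](C)(C)C(C)(C)C)C(C)(C)[C@@H]2CC[C@@]1(C)O
F0 | step 11 | none | none
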